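**Plan**

1. Numbering: ring C1 (bears C7, the CH2OAc carbon), C2 (=CH), C3 (C=O), C4 (epoxide carbon bearing the chain), C5 (epoxide CH), C6 (C=O); chain C1' (CHOAc) to C6' (CHO).
2. Cuts, backwards: C1'–OAc and the C6' aldehyde to silyl ethers; the C1=C2 alkene to a cyclopentadiene adduct (retro-Diels–Alder); the oxirane C4–O–C5 to the C4=C5 enedione of that adduct; C7–OAc to a methyl ester on C1; the two norbornene bonds at C1 and C2 (key step); the quinone to a 1,4-dimethoxyarene; C4–C1' to an arylmagnesium plus a dienal; C3'–CH3 and C1'–C2' to an enyne by methylalumination and formaldehyde.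
3. Enabling feature: C1=C2 lies between the C6 ketone and the C1 carboxyl carbon (C7 at the ester level), so it alone is a chelating, electron-poor dienophile. Masking it as a norbornene ring leaves C4=C5 as the only enedione alkene and folds the tricycle so that one face of C4=C5 is exposed.
4. Forward order: the side chain is built and joined to the arene (C4–C1'), the arene is oxidised to the quinone ring, the norbornene ring is fused on at C1–C2, the oxirane ring is closed on C4–C5, the norbornene ring is expelled, and the end groups are adjusted.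
5. Stereochemistry: C1' from oxazaborolidine reduction of the aryl dienyl ketone; the four ring centres of the adduct from endo addition under a chiral Sm(OTf)3–pybox catalyst; C4/C5 from convex-face epoxidation of the adduct, which stores the chirality before C1 and C2 return to sp2; alkene geometry from the E-enynol and syn-carboalumination.

Key step: step 11

Assumption 1 (step 7): the s-cis, β,β-disubstituted dienyl group is taken to act as the larger carbonyl substituent and the twisted ortho-methoxyaryl group as the smaller; the catalyst enantiomer that delivers the drawn configuration is fixed in a model reduction.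

Assumption 2 (step 11): the route is written for the pybox ligand in the antipode that opens the C1-Si/C2-Re face of the chelated quinone; the sense would be fixed on a model quinone.

**Route**

Step 1
Reactants: 1 (E)-pent-2-en-4-yn-1-ol
Product: 2 (E)-tert-butyl(pent-2-en-4-yn-1-yloxy)diphenylsilane
Conditions: TBDPSCl, imidazole, CH2Cl2, 0 °C to rt
Reagents that add atoms: tert-butylchlorodiphenylsilane, CC(C)(C)[Si](Cl)(c1ccccc1)c1ccccc1
Why: Imidazole-promoted silylation of a primary alcohol; the bulky, acid-stable tert-butyldiphenylsilyl ether is chosen so that C6'–O survives the later (NH4)2Ce(NO3)6 oxidation.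

Step 2
Reactants: 2 (E)-tert-butyl(pent-2-en-4-yn-1-yloxy)diphenylsilane
Product: 4 (2E,4E)-6-(tert-butyldiphenylsilyloxy)-3-methylhexa-2,4-dien-1-ol, via alkenyldimethylalane 3 (not isolated)
Conditions: Me3Al (2.5 equiv), Cp2ZrCl2 (25 mol %), CH2Cl2, 0 °C to rt; then (CH2O)n, 0 °C to rt; aq. KNaC4H4O6
Reagents that add atoms: trimethylaluminium, C[Al](C)C; paraformaldehyde (as formaldehyde), C=O
Why: Negishi Cp2ZrCl2-catalysed carboalumination adds methyl and aluminium syn across the terminal alkyne with methyl on the internal carbon, which fixes the E geometry of C2'=C3', and the alkenylalane is then hydroxymethylated by formaldehyde with retention.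

Step 3
Reactants: 4 (2E,4E)-6-(tert-butyldiphenylsilyloxy)-3-methylhexa-2,4-dien-1-ol
Product: 5 (2E,4E)-6-(tert-butyldiphenylsilyloxy)-3-methylhexa-2,4-dienal
Conditions: MnO2 (activated, excess), CH2Cl2, rt
Reagents that add atoms: none
Why: MnO2 oxidation of a primary allylic alcohol stops at the aldehyde and leaves the alkene geometry and the silyl ether untouched.

Step 4
Reactants: 6 methyl 2,5-dimethoxybenzoate
Product: 7 methyl 4-iodo-2,5-dimethoxybenzoate
Conditions: NIS, CF3CO2H, MeCN, rt to 60 °C
Reagents that add atoms: N-iodosuccinimide, O=C1CCC(=O)N1I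
Why: Electrophilic aromatic iodination should go to C4, ortho to the 5-methoxy group (the donor not conjugated with the ester) and less hindered than the other ortho position next to the ester.

Step 5
Reactants: 7 methyl 4-iodo-2,5-dimethoxybenzoate; 5 (2E,4E)-6-(tert-butyldiphenylsilyloxy)-3-methylhexa-2,4-dienal
Product: 9 racemic methyl 4-[(2E,4E)-6-(tert-butyldiphenylsilyloxy)-1-hydroxy-3-methylhexa-2,4-dien-1-yl]-2,5-dimethoxybenzoate, via arylmagnesium chloride 8 (not isolated)
Conditions: i-PrMgCl·LiCl, THF, −40 °C; then 5, −40 to −10 °C; aq. NH4Cl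
Reagents that add atoms: none
Why: Iodine–magnesium exchange is fast at −40 °C next to the ortho methoxy group and tolerates the methyl ester, and the aryl Grignard reagent adds 1,2 to the enal (Grignard addition) to form C4–C1'; the carbinol centre is formed racemic and is corrected in steps 6 and 7.

Step 6
Reactants: 9 racemic methyl 4-[(2E,4E)-6-(tert-butyldiphenylsilyloxy)-1-hydroxy-3-methylhexa-2,4-dien-1-yl]-2,5-dimethoxybenzoate
Product: 10 methyl 4-[(2E,4E)-6-(tert-butyldiphenylsilyloxy)-3-methylhexa-2,4-dienoyl]-2,5-dimethoxybenzoate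
Conditions: MnO2 (activated, excess), CH2Cl2, rt, dark
Reagents that add atoms: none
Why: MnO2 oxidises the doubly activated (benzylic and allylic) secondary alcohol to the aryl dienyl ketone without touching the ester or the silyl ether.

Step 7
Reactants: 10 methyl 4-[(2E,4E)-6-(tert-butyldiphenylsilyloxy)-3-methylhexa-2,4-dienoyl]-2,5-dimethoxybenzoate
Product: 11 methyl 4-[(1S,2E,4E)-6-(tert-butyldiphenylsilyloxy)-1-hydroxy-3-methylhexa-2,4-dien-1-yl]-2,5-dimethoxybenzoate
Conditions: 2-methyl-CBS-oxazaborolidine (20 mol %; the antipode that gives the (1'S)-carbinol), catecholborane, toluene, −78 to −40 °C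
Reagents that add atoms: none
Why: Corey–Bakshi–Shibata reduction delivers hydride 1,2 to one carbonyl face, and with the dienyl group bound as the larger substituent the chosen catalyst enantiomer should give the (1'S)-carbinol, while catecholborane at low temperature spares the ester and the diene.

Step 8
Reactants: 11 methyl 4-[(1S,2E,4E)-6-(tert-butyldiphenylsilyloxy)-1-hydroxy-3-methylhexa-2,4-dien-1-yl]-2,5-dimethoxybenzoate
Product: 12 methyl 4-[(1S,2E,4E)-1-(tert-butyldimethylsilyloxy)-6-(tert-butyldiphenylsilyloxy)-3-methylhexa-2,4-dien-1-yl]-2,5-dimethoxybenzoate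
Conditions: TBSCl, imidazole, DMF, rt
Reagents that add atoms: tert-butylchlorodimethylsilane, CC(C)(C)[Si](C)(C)Cl
Why: Imidazole-promoted silylation under basic conditions avoids ionisation of the benzylic–allylic C1'–O bond, so the C1' configuration is kept.

Step 9
Reactants: 12 methyl 4-[(1S,2E,4E)-1-(tert-butyldimethylsilyloxy)-6-(tert-butyldiphenylsilyloxy)-3-methylhexa-2,4-dien-1-yl]-2,5-dimethoxybenzoate
Product: 13 methyl 4-[(1S,2E,4E)-1-(tert-butyldimethylsilyloxy)-6-(tert-butyldiphenylsilyloxy)-3-methylhexa-2,4-dien-1-yl]-3,6-dioxocyclohexa-1,4-diene-1-carboxylate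
Conditions: (NH4)2Ce(NO3)6 (2.5 equiv), MeCN–H2O, 0 °C, a few minutes; cold extraction, dried solution used at once
Reagents that add atoms: water, O
Why: Oxidative demethylation of the 1,4-dimethoxyarene gives the p-quinone with its oxygens taken from water, both silyl ethers should tolerate the short exposure at 0 °C, and the labile quinone ester is carried straight into step 11.

Step 10
Reactants: 14 dicyclopentadiene
Product: 15 cyclopentadiene
Conditions: neat, 170–180 °C, distillation into a receiver at −78 °C
Reagents that add atoms: none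
Why: Thermal retro-Diels–Alder cracking of the dimer gives two equivalents of the monomer, which is used cold and freshly distilled.

Step 11
Reactants: 13 quinone ester; 15 cyclopentadiene
Product: 16 endo cyclopentadiene adduct across C1–C2 of 13 (C1-Si/C2-Re face; C1 ester and C2–H cis and turned away from the CH=CH bridge)
Conditions: Sm(OTf)3 (10 mol %), 2,6-bis(4-phenyl-2-oxazolin-2-yl)pyridine (12 mol %, in the antipode that leads to 16), 4 Å molecular sieves, CH2Cl2–THF, −78 °C; 15 (3 equiv) added last
Reagents that add atoms: none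
Why: The trivalent samarium centre, held by the tridentate pybox ligand, binds 13 through the C6 carbonyl and the ester carbonyl, which lowers the LUMO of C1=C2 alone, and cyclopentadiene then adds in a concerted, asynchronous [4+2] cycloaddition. The closest known reaction type is the Sm(OTf)3–pybox-catalysed enantioselective Diels–Alder reaction of 2-alkoxycarbonyl-1,4-benzoquinones with dienes. The one ring that closes is the six-membered carbocycle of the norbornene, formed by intermolecular suprafacial [4+2] closure of the two bonds from the diene termini to C1 and C2. C1 and C2 become cis because the dienophile reacts suprafacially, the two bridgehead centres follow from the endo orientation (enedione ring beneath the diene, Alder rule), and the absolute sense, addition to the C1-Si/C2-Re face, is imposed by the ligand because C1' is too far from C1=C2 to interfere. The step needs site selectivity (C1=C2 over C4=C5), endo selectivity and dienophile-face selectivity; the first is secured by two-point binding of the β-keto ester unit, the second by secondary overlap with the C3 and C6 carbonyls, and the third by the catalyst at −78 °C, where the uncatalysed path is slowest. The quaternary C1 also prevents enolisation of the adduct to a hydroquinone.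

Step 12
Reactants: 16 endo adduct
Product: 17 triol (C7 primary alcohol and C3/C6 allylic carbinols as an epimer mixture)
Conditions: i-Bu2AlH (excess), CH2Cl2, −78 °C; aq. KNaC4H4O6
Reagents that add atoms: none
Why: Hydride reduction by i-Bu2AlH takes the ester to the primary alcohol and both enone carbonyls 1,2 to allylic alcohols; the new C3 and C6 carbinol centres are not controlled and are erased in step 14.

Step 13
Reactants: 17 triol
Product: 18 C7 monoacetate of the triol
Conditions: AcCl (1.1 equiv), 2,4,6-collidine, CH2Cl2, −78 °C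
Reagents that add atoms: acetyl chloride, CC(=O)Cl
Why: Acetyl chloride with a hindered pyridine base at −78 °C acylates primary hydroxyl groups selectively over secondary ones (selective acylation), so only C7–OH on the open convex face should be esterified.

Step 14
Reactants: 18 C7 monoacetate of the triol
Product: 19 C7-acetoxy tricyclic enedione
Conditions: Dess–Martin periodinane, CH2Cl2, 0 °C to rt
Reagents that add atoms: none
Why: Dess–Martin oxidation returns both secondary allylic alcohols to ketones and restores the C4=C5 enedione without epimerising C2, and the acetate prevents retro-aldol loss of C7.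

Step 15
Reactants: 19 C7-acetoxy tricyclic enedione
Product: 20 C4–C5 epoxide of 19 with the oxygen cis to C7 and C2–H
Conditions: t-BuOOH (anhydrous, in decane), DBU, CH2Cl2, 0 °C
Reagents that add atoms: tert-butyl hydroperoxide, CC(C)(C)OO
Why: Weitz–Scheffer nucleophilic epoxidation: the peroxide anion adds to C5 and the enolate closes onto oxygen, and attack from the convex face of the folded endo tricycle (the face carrying C7 and the C2 hydrogen) sets C4 and C5 together in the target configuration; the poor silyloxy leaving group at C1' disfavours β-elimination.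

Step 16
Reactants: 20 epoxide adduct
Product: 21 epoxyquinone with C7 acetate and C1' and C6' silyl ethers
Conditions: Ph2O (high dilution), 230 °C, N2 stream, about 10 min
Reagents that add atoms: none
Why: Retro-Diels–Alder reaction: brief heating expels volatile cyclopentadiene, helped by the quaternary C1, while the oxirane centres C4 and C5 are untouched, and high dilution limits cycloaddition between the side-chain diene and the freed C1=C2.

Step 17
Reactants: 21 epoxyquinone bis-silyl ether
Product: 22 epoxyquinone C1',C6'-diol
Conditions: HF·pyridine, pyridine, THF, 0 °C to rt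
Reagents that add atoms: none
Why: Fluoride-driven cleavage of both silyl ethers (desilylation) in a buffered medium that the electron-poor oxirane, the quinone and the acetate should tolerate.

Step 18
Reactants: 22 epoxyquinone C1',C6'-diol
Product: 23 epoxyquinone C6' aldehyde with free C1' hydroxyl
Conditions: TEMPO (10 mol %), PhI(OAc)2 (1.1 equiv), CH2Cl2, rt
Reagents that add atoms: none
Why: Oxoammonium (TEMPO) oxidation takes the primary allylic alcohol to the dienal far faster than it attacks the hindered secondary C1' alcohol and does not over-oxidise under anhydrous conditions.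

Step 19
Reactants: 23 epoxyquinone C6' aldehyde with free C1' hydroxyl
Product: 24 CNP0307549.1
Conditions: Ac2O, pyridine, DMAP (cat.), CH2Cl2, 0 °C
Reagents that add atoms: acetic anhydride, CC(=O)OC(C)=O
Why: DMAP-catalysed acylation of the remaining secondary alcohol (esterification) proceeds with retention at C1' under conditions mild enough for the epoxyquinone and the dienal.

**Compound list**

1 | (E)-pent-2-en-4-yn-1-ol | C#C/C=C/CO | starting material
2 | (E)-tert-butyl(pent-2-en-4-yn-1-yloxy)diphenylsilane | C#C/C=C/CO[Si](c1ccccc1)(c1ccccc1)C(C)(C)C | intermediate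
3 | [(1E,3E)-5-(tert-butyldiphenylsilyloxy)-2-methylpenta-1,3-dien-1-yl]dimethylalane (formed in the flask) | C[Al](C)/C=C(C)/C=C/CO[Si](c1ccccc1)(c1ccccc1)C(C)(C)C | intermediate
4 | (2E,4E)-6-(tert-butyldiphenylsilyloxy)-3-methylhexa-2,4-dien-1-ol | OC/C=C(C)/C=C/CO[Si](c1ccccc1)(c1ccccc1)C(C)(C)C | intermediate
5 | (2E,4E)-6-(tert-butyldiphenylsilyloxy)-3-methylhexa-2,4-dienal | O=C/C=C(C)/C=C/CO[Si](c1ccccc1)(c1ccccc1)C(C)(C)C | intermediate
6 | methyl 2,5-dimethoxybenzoate | COC(=O)c1cc(OC)ccc1OC | starting material
7 | methyl 4-iodo-2,5-dimethoxybenzoate | COC(=O)c1cc(OC)c(I)cc1OC | intermediate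
8 | [2,5-dimethoxy-4-(methoxycarbonyl)phenyl]magnesium chloride (formed in the flask) | COC(=O)c1cc(OC)c([Mg]Cl)cc1OC | intermediate
9 | racemic methyl 4-[(2E,4E)-6-(tert-butyldiphenylsilyloxy)-1-hydroxy-3-methylhexa-2,4-dien-1-yl]-2,5-dimethoxybenzoate | COC(=O)c1cc(OC)c(cc1OC)C(O)/C=C(C)/C=C/CO[Si](c2ccccc2)(c2ccccc2)C(C)(C)C | intermediate
10 | methyl 4-[(2E,4E)-6-(tert-butyldiphenylsilyloxy)-3-methylhexa-2,4-dienoyl]-2,5-dimethoxybenzoate | COC(=O)c1cc(OC)c(cc1OC)C(=O)/C=C(C)/C=C/CO[Si](c2ccccc2)(c2ccccc2)C(C)(C)C | intermediate
11 | methyl 4-[(1S,2E,4E)-6-(tert-butyldiphenylsilyloxy)-1-hydroxy-3-methylhexa-2,4-dien-1-yl]-2,5-dimethoxybenzoate | COC(=O)c1cc(OC)c(cc1OC)[C@@H](O)/C=C(C)/C=C/CO[Si](c2ccccc2)(c2ccccc2)C(C)(C)C | intermediate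
12 | methyl 4-[(1S,2E,4E)-1-(tert-butyldimethylsilyloxy)-6-(tert-butyldiphenylsilyloxy)-3-methylhexa-2,4-dien-1-yl]-2,5-dimethoxybenzoate | COC(=O)c1cc(OC)c(cc1OC)[C@H](/C=C(C)/C=C/CO[Si](c2ccccc2)(c2ccccc2)C(C)(C)C)O[Si](C)(C)C(C)(C)C | intermediate
13 | methyl 4-[(1S,2E,4E)-1-(tert-butyldimethylsilyloxy)-6-(tert-butyldiphenylsilyloxy)-3-methylhexa-2,4-dien-1-yl]-3,6-dioxocyclohexa-1,4-diene-1-carboxylate | COC(=O)C1=CC(=O)C([C@H](/C=C(C)/C=C/CO[Si](c2ccccc2)(c2ccccc2)C(C)(C)C)O[Si](C)(C)C(C)(C)C)=CC1=O | intermediate
14 | dicyclopentadiene | C1C=CC2C1C1CC2C=C1 | starting material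
15 | cyclopentadiene | C1=CCC=C1 | intermediate
16 | endo adduct of 15 across C1–C2 of 13 on the C1-Si/C2-Re face: norbornene-fused cyclohexenedione with C1 CO2Me and C2–H cis and on the face away from the CH=CH bridge, and the (1'S) bis-silyl chain on C4 | COC(=O)[C@@]12C(=O)C=C([C@H](/C=C(C)/C=C/CO[Si](c4ccccc4)(c4ccccc4)C(C)(C)C)O[Si](C)(C)C(C)(C)C)C(=O)[C@@H]1[C@@H]3C=C[C@H]2C3 | intermediate
17 | triol from 16: C7 CH2OH on C1 and C3/C6 allylic carbinols (epimer mixture) | OC[C@@]12C(O)C=C([C@H](/C=C(C)/C=C/CO[Si](c4ccccc4)(c4ccccc4)C(C)(C)C)O[Si](C)(C)C(C)(C)C)C(O)[C@@H]1[C@@H]3C=C[C@H]2C3 | intermediate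
18 | C7 monoacetate of 17 | CC(=O)OC[C@@]12C(O)C=C([C@H](/C=C(C)/C=C/CO[Si](c4ccccc4)(c4ccccc4)C(C)(C)C)O[Si](C)(C)C(C)(C)C)C(O)[C@@H]1[C@@H]3C=C[C@H]2C3 | intermediate
19 | C7-acetoxy tricyclic enedione (C3 and C6 ketones, C4=C5 alkene) | CC(=O)OC[C@@]12C(=O)C=C([C@H](/C=C(C)/C=C/CO[Si](c4ccccc4)(c4ccccc4)C(C)(C)C)O[Si](C)(C)C(C)(C)C)C(=O)[C@@H]1[C@@H]3C=C[C@H]2C3 | intermediate
20 | C4–C5 epoxide of 19, oxygen on the convex face, cis to C7 and C2–H | CC(=O)OC[C@@]12C(=O)[C@H]4O[C@@]4([C@H](/C=C(C)/C=C/CO[Si](c5ccccc5)(c5ccccc5)C(C)(C)C)O[Si](C)(C)C(C)(C)C)C(=O)[C@@H]1[C@@H]3C=C[C@H]2C3 | intermediate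
21 | epoxyquinone with the oxirane configuration of the target, C7 acetate, C1' tert-butyldimethylsilyl ether (1'S) and C6' tert-butyldiphenylsilyl ether | CC(=O)OCC1=CC(=O)[C@]2([C@H](/C=C(C)/C=C/CO[Si](c3ccccc3)(c3ccccc3)C(C)(C)C)O[Si](C)(C)C(C)(C)C)O[C@@H]2C1=O | intermediate
22 | epoxyquinone C1',C6'-diol (C7 acetate kept) | CC(=O)OCC1=CC(=O)[C@]2([C@H](/C=C(C)/C=C/CO)O)O[C@@H]2C1=O | intermediate
23 | epoxyquinone with C6' aldehyde and free C1' hydroxyl | CC(=O)OCC1=CC(=O)[C@]2([C@H](/C=C(C)/C=C/C=O)O)O[C@@H]2C1=O | intermediate
24 | CNP0307549.1, (4R,5S,1'S) in the route numbering, C7 and C1' acetates, (2'E,4'E)-dienal | CC(=O)OCC1=CC(=O)[C@]2([C@H](/C=C(C)/C=C/C=O)OC(C)=O)O[C@@H]2C1=O | target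

**Step count and risks**

Total: 19 steps. Longest linear sequence: 17 steps (steps 1–3, 5–9 and 11–19, from 1).

Step 11. Facial selectivity may be poor because uncatalysed addition of cyclopentadiene to the very electrophilic quinone ester competes even at −78 °C; the quinone may also be lost by cycloaddition through its own side-chain diene while it waits. The fallback gives up catalyst control. It sets out from 13 and 15, which are combined without Lewis acid in CH2Cl2 at −78 °C. The thermal endo cycloaddition at the ester-bearing alkene should give both facial adducts, 16 and the C1-Re/C2-Si endo adduct F1. Because C1' is already fixed these are diastereomers and are separated by chromatography. The route is rejoined at 16.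

Step 7. Hydride delivery may discriminate weakly because the aryl and dienyl groups are of similar steric demand, and the diene may be hydroborated. The fallback is a classical resolution that sets out from racemic 9, so step 6 is skipped. Steglich esterification with (S)-2-methoxy-2-phenylacetic acid (DCC, DMAP, CH2Cl2, 0 °C) gives the (S)-O-methylmandelate of the (1'S)-alcohol F2 and the (S)-O-methylmandelate of the (1'R)-alcohol F3. These are separated by chromatography and assigned by the usual shielding model for such esters. Methanolysis of F2 (K2CO3, MeOH, 0 °C) releases the alcohol, and the route is rejoined at 11.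

Step 13. Site selectivity among the three hydroxyl groups may be lost, through acetylation of a secondary allylic hydroxyl or acetyl migration from C7–O to C6–O. The fallback reverses the order of oxidation and acetylation and sets out from triol 17. Activated MnO2 in large excess (CH2Cl2, rt) oxidises only the two allylic carbinols and leaves the neopentyl primary alcohol, giving the C7-hydroxymethyl tricyclic enedione F4. Ac2O and pyridine at 0 °C then acetylate C7–OH, and the route is rejoined at 19.

**Further compounds**

F1 | step 11 | endo adduct of 15 on the C1-Re/C2-Si face of 13 (facial diastereomer of 16) | COC(=O)[C@]12C(=O)C=C([C@H](/C=C(C)/C=C/CO[Si](c4ccccc4)(c4ccccc4)C(C)(C)C)O[Si](C)(C)C(C)(C)C)C(=O)[C@H]1[C@H]3C=C[C@@H]2C3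
F2 | step 7 | (S)-2-methoxy-2-phenylacetate of the (1'S)-alcohol 11 | COC(=O)c1cc(OC)c(cc1OC)[C@H](/C=C(C)/C=C/CO[Si](c2ccccc2)(c2ccccc2)C(C)(C)C)OC(=O)[C@@H](OC)c2ccccc2
F3 | step 7 | (S)-2-methoxy-2-phenylacetate of the (1'R)-alcohol | COC(=O)c1cc(OC)c(cc1OC)[C@@H](/C=C(C)/C=C/CO[Si](c2ccccc2)(c2ccccc2)C(C)(C)C)OC(=O)[C@@H](OC)c2ccccc2
F4 | step 13 | C7-hydroxymethyl tricyclic enedione | OC[C@@]12C(=O)C=C([C@H](/C=C(C)/C=C/CO[Si](c4ccccc4)(c4ccccc4)C(C)(C)C)O[Si](C)(C)C(C)(C)C)C(=O)[C@@H]1[C@@H]3C=C[C@H]2C3
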